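**Plan**

- Retrosynthesis: the benzyl ether and the O-methyl group on naphthalene C4 are removed first. Ring A of the naphthalene (C1, C2, C3, C4, closed onto C4a and C8a) is then cut at C1–C8a and C4–C4a. C1 carries chroman C4 and C4 carries an oxygen peri to the C5 methoxy group, which is the pattern left by a 4-substituted 1,1-dioxygenated diene adding to 3-methoxybenzyne.
- The diene, a vinylketene silyl acetal, goes back through the (E)-β,γ-unsaturated ester, the C4 acetaldehyde and the trans-4-allylchroman to a (2R)-chroman-4-ol made from 2',6'-dihydroxyacetophenone. The aryne comes from 2-iodo-3-methoxyphenyl triflate, made from 3-methoxyphenol.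
- Forward: the pyran ring closes first (as a chromone), the C4 side chain is grown into the diene, and ring A closes last on the aryne, which brings ring B with it.
- Stereochemistry: C2 comes from an enantioselective copper hydride conjugate reduction of the chromone. C4 comes from trans-selective allylation of the chroman-4-yl cation under control of C2. The E geometry of the diene is fixed by a deconjugative Knoevenagel–Doebner condensation rather than by γ-deprotonation of a conjugated (E)-enoate, which is known to favour the Z-dienolate.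

Key step: step 14

Remark (assumption): the (S)-antipode of the bisphosphine in step 3 is written as the one that leads to the (2R)-chromanone; if the copper hydride proves to attack the other face, the (R)-ligand is used and nothing else changes.

**Route**

Step 1
Reactants: 1 2',6'-dihydroxyacetophenone
Product: 2 1-[2-(benzyloxy)-6-hydroxyphenyl]ethan-1-one
Conditions: BnBr (1.05 equiv), K2CO3 (1.2 equiv), acetone, reflux
Reagents that add atoms: benzyl bromide, BrCc1ccccc1
Why: Williamson etherification with one equivalent of halide should stop at the mono-ether, because the remaining phenol is held in a hydrogen bond to the ketone and is the poorer nucleophile.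

Step 2
Reactants: 2 1-[2-(benzyloxy)-6-hydroxyphenyl]ethan-1-one; 3 ethyl acetate
Product: 5 5-(benzyloxy)-2-methyl-4H-chromen-4-one, via aryl 1,3-diketone 4 (not isolated)
Conditions: NaH (4 equiv), 3 (6 equiv), THF, reflux; then HCl (cat.), MeOH, 50 °C
Reagents that add atoms: none
Why: Claisen condensation of the ketone enolate with ethyl acetate followed by acid-catalysed cyclodehydration is the classical 2-methylchromone synthesis, and the benzyl aryl ether tolerates both stages.

Step 3
Reactants: 5 5-(benzyloxy)-2-methyl-4H-chromen-4-one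
Product: 6 (2R)-5-(benzyloxy)-2-methyl-2,3-dihydro-4H-chromen-4-one
Conditions: Cu(OAc)2 (5 mol %), (S)-DTBM-SEGPHOS (5.5 mol %), (EtO)2MeSiH (2 equiv), t-BuOH (2 equiv), toluene, 0 °C
Reagents that add atoms: none
Why: Enantioselective copper hydride conjugate reduction, known for 2-alkylchromones, delivers hydride to C2 from the face selected by the chiral bisphosphine and so sets C2 as R; any ketone reduced further is simply the product of step 4.

Step 4
Reactants: 6 (2R)-5-(benzyloxy)-2-methyl-2,3-dihydro-4H-chromen-4-one
Product: 7 (2R,4S)-5-(benzyloxy)-2-methyl-3,4-dihydro-2H-chromen-4-ol (cis; any 4R epimer is carried along)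
Conditions: NaBH4, MeOH, 0 °C
Reagents that add atoms: none
Why: Borohydride reduction of the ketone with axial hydride delivery should give mainly the cis alcohol, and the C4 configuration is erased in step 5, so the epimer ratio is without consequence.

Step 5
Reactants: 7 (2R,4S)-5-(benzyloxy)-2-methyl-3,4-dihydro-2H-chromen-4-ol; 8 allyltrimethylsilane
Product: 10 (2R,4R)-5-(benzyloxy)-2-methyl-4-(prop-2-en-1-yl)-3,4-dihydro-2H-chromene (2,4-trans), via chroman-4-yl cation 9 (not isolated)
Conditions: 8 (3 equiv), Bi(OTf)3 (5 mol %), CH2Cl2, −20 → 0 °C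
Reagents that add atoms: none
Why: Hosomi–Sakurai-type SN1 allylation of a benzylic alcohol: the cation, stabilised by two ortho oxygens, adopts a half-chair with the C2 methyl pseudo-equatorial and is attacked pseudo-axially at C4, which places the allyl group trans to the methyl group (4R) and out of the plane of the peri benzyloxy group.

Step 6
Reactants: 10 (2R,4R)-5-(benzyloxy)-2-methyl-4-(prop-2-en-1-yl)-3,4-dihydro-2H-chromene
Product: 12 2-[(2R,4S)-5-(benzyloxy)-2-methyl-3,4-dihydro-2H-chromen-4-yl]acetaldehyde, via 1,2-diol 11 (not isolated)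
Conditions: OsO4 (2 mol %), NaIO4 (4 equiv), 2,6-lutidine (2 equiv), dioxane/H2O 3:1, rt
Reagents that add atoms: osmium tetroxide, O=[Os](=O)(=O)=O; sodium periodate, [Na+].[O-]I(=O)(=O)=O
Why: Lemieux–Johnson oxidation (catalytic dihydroxylation of the terminal alkene and periodate cleavage of the diol) should give the aldehyde while leaving the electron-rich resorcinol-type ring alone, which ozone might not.

Step 7
Reactants: 12 2-[(2R,4S)-5-(benzyloxy)-2-methyl-3,4-dihydro-2H-chromen-4-yl]acetaldehyde; 13 malonic acid
Product: 16 (3E)-4-[(2R,4S)-5-(benzyloxy)-2-methyl-3,4-dihydro-2H-chromen-4-yl]but-3-enoic acid, via alkylidenemalonic acid 14 (not isolated), via vinylmalonic acid 15 (not isolated)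
Conditions: 13 (2 equiv), piperidinium acetate (10 mol %), DMSO, 100 °C
Reagents that add atoms: none
Why: Knoevenagel–Doebner condensation in its deconjugative variant: the alkylidenemalonic acid equilibrates to the β,γ-unsaturated diacid, which decarboxylates faster, a sequence known to give (E)-alk-3-enoic acids, so the E geometry of the future diene terminus is fixed here.

Step 8
Reactants: 16 (3E)-4-[(2R,4S)-5-(benzyloxy)-2-methyl-3,4-dihydro-2H-chromen-4-yl]but-3-enoic acid
Product: 17 methyl (3E)-4-[(2R,4S)-5-(benzyloxy)-2-methyl-3,4-dihydro-2H-chromen-4-yl]but-3-enoate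
Conditions: Me3SiCHN2 (1.5 equiv), toluene/MeOH 3:1, 0 °C → rt
Reagents that add atoms: trimethylsilyldiazomethane, C[Si](C)(C)C=[N+]=[N-]
Why: Esterification with trimethylsilyldiazomethane in methanol is neutral, so the β,γ-double bond should neither move into conjugation nor lose its geometry.

Step 9
Reactants: 17 methyl (3E)-4-[(2R,4S)-5-(benzyloxy)-2-methyl-3,4-dihydro-2H-chromen-4-yl]but-3-enoate
Product: 19 tert-butyl({(3E)-4-[(2R,4S)-5-(benzyloxy)-2-methyl-3,4-dihydro-2H-chromen-4-yl]-1-methoxybuta-1,3-dien-1-yl}oxy)dimethylsilane (ketene acetal geometry immaterial), via lithium dienolate 18 (not isolated)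
Conditions: LiN(i-Pr)2 (1.15 equiv), THF, −78 °C; then TBSCl (1.3 equiv), DMPU, −78 → 0 °C; pentane, cold aq. NaHCO3, used crude
Reagents that add atoms: tert-butyldimethylsilyl chloride, CC(C)(C)[Si](C)(C)Cl
Why: Ireland-type enolisation removes the doubly activated α-proton and the dienolate is silylated on oxygen in the presence of DMPU; the C3=C4 bond is never broken and should keep its E geometry, and the tert-butyldimethylsilyl acetal is robust enough to be handled.

Step 10
Reactants: 20 3-methoxyphenol
Product: 21 1-methoxy-3-(methoxymethoxy)benzene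
Conditions: MOMCl (1.3 equiv), i-Pr2NEt (1.5 equiv), CH2Cl2, 0 °C → rt
Reagents that add atoms: chloromethyl methyl ether, COCCl
Why: Standard O-alkylation of a phenol gives the methoxymethyl ether, which serves as the second directing group for metalation.

Step 11
Reactants: 21 1-methoxy-3-(methoxymethoxy)benzene
Product: 23 2-iodo-1-methoxy-3-(methoxymethoxy)benzene, via aryllithium 22 (not isolated)
Conditions: n-BuLi (1.1 equiv), THF, 0 °C → rt; then I2 (1.2 equiv), −78 °C → rt
Reagents that add atoms: iodine, II
Why: Directed ortho-metalation takes place at the position flanked by both oxygen substituents, and iodine quenches the aryllithium there.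

Step 12
Reactants: 23 2-iodo-1-methoxy-3-(methoxymethoxy)benzene
Product: 24 2-iodo-3-methoxyphenol
Conditions: HCl (cat.), MeOH, 50 °C
Reagents that add atoms: none
Why: Acid-catalysed methanolysis cleaves the acetal-type methoxymethyl ether and leaves the aryl methyl ether and the iodide untouched.

Step 13
Reactants: 24 2-iodo-3-methoxyphenol
Product: 25 2-iodo-3-methoxyphenyl trifluoromethanesulfonate
Conditions: Tf2O (1.2 equiv), pyridine (2 equiv), CH2Cl2, 0 °C
Reagents that add atoms: trifluoromethanesulfonic anhydride, O=S(=O)(OS(=O)(=O)C(F)(F)F)C(F)(F)F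
Why: O-Sulfonylation of the phenol gives the ortho-iodoaryl triflate, the established aryne precursor for halogen–lithium exchange.

Step 14
Reactants: 19 tert-butyl({(3E)-4-[(2R,4S)-5-(benzyloxy)-2-methyl-3,4-dihydro-2H-chromen-4-yl]-1-methoxybuta-1,3-dien-1-yl}oxy)dimethylsilane; 25 2-iodo-3-methoxyphenyl trifluoromethanesulfonate
Product: 30 4-[(2R,4S)-5-(benzyloxy)-2-methyl-3,4-dihydro-2H-chromen-4-yl]-8-methoxynaphthalen-1-ol, via 2-lithioaryl triflate 26 (not isolated), via 3-methoxybenzyne 27 (not isolated), via dihydronaphthalene ketal 28 (not isolated), via 4H-naphthalen-1-one 29 (not isolated)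
Conditions: 19 (1 equiv), 25 (2 equiv), THF, −78 °C, n-BuLi (2 equiv, slow addition); then Bu4NF (3 equiv), −78 °C → rt; aq. NH4Cl
Reagents that add atoms: none
Why: Iodine–lithium exchange on 25 is faster than attack of n-BuLi on the silyl acetal, and the lithioaryl triflate loses LiOTf at −78 °C to release 3-methoxybenzyne in the presence of the diene. The aryne is distorted so that the carbon remote from the methoxy group is the electrophilic one; diene C4, the γ-carbon of the vinylogous ketene acetal and its most nucleophilic site, bonds there and the acetal carbon C1 bonds next to the methoxy group, the head-to-head sense known for 3-alkoxybenzynes with ketene silyl acetals. Ring A closes in a concerted but asynchronous [4+2] cycloaddition through the s-cis diene (both bonds in one six-membered transition state), the closest known class being aryne Diels–Alder reactions of acyclic 1-oxygenated dienes. No stereocentre of the product is created, since the sp3 carbon of the adduct that bears the chromanyl group is lost on aromatisation, and chroman C2 and C4 are not touched at −78 °C. Fluoride then removes the silyl group, the hemiketal expels methoxide, and the 4H-naphthalen-1-one tautomerises to the naphthol. The step needs periselectivity for [4+2] over [2+2] and the orientation described; the (3E) geometry fixed in step 7 makes the s-cis conformer accessible, and the methoxy group of the aryne together with the polarity of the diene secures the orientation.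

Step 15
Reactants: 30 4-[(2R,4S)-5-(benzyloxy)-2-methyl-3,4-dihydro-2H-chromen-4-yl]-8-methoxynaphthalen-1-ol
Product: 31 (2R,4S)-5-(benzyloxy)-4-(4,5-dimethoxynaphthalen-1-yl)-2-methyl-3,4-dihydro-2H-chromene
Conditions: MeI (5 equiv), K2CO3 (3 equiv), DMF, 40 °C
Reagents that add atoms: iodomethane, CI
Why: Williamson methylation of the peri-hydrogen-bonded naphthol should go with excess iodide in DMF, and any 1-methoxy compound formed in step 14 by loss of silanol instead of methanol is identical with this product.

Step 16
Reactants: 31 (2R,4S)-5-(benzyloxy)-4-(4,5-dimethoxynaphthalen-1-yl)-2-methyl-3,4-dihydro-2H-chromene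
Product: 32 (2R,4S)-4-(4,5-dimethoxynaphthalen-1-yl)-2-methyl-3,4-dihydro-2H-chromen-5-ol (cladonaphchrom A)
Conditions: H2 (1 atm), Pd/C (10 wt %), EtOAc/MeOH, rt
Reagents that add atoms: none
Why: Hydrogenolysis of the benzyl aryl ether over Pd/C should free the phenol while the naphthalene, the aryl alkyl ether bond of the chroman and the tertiary benzylic C4–H stay intact at ambient pressure and temperature.

**Compound list**

1 | 2',6'-dihydroxyacetophenone | CC(=O)c1c(O)cccc1O | starting material
2 | 1-[2-(benzyloxy)-6-hydroxyphenyl]ethan-1-one | CC(=O)c1c(O)cccc1OCc1ccccc1 | intermediate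
3 | ethyl acetate | CCOC(C)=O | starting material
4 | 1-[2-(benzyloxy)-6-hydroxyphenyl]butane-1,3-dione | CC(=O)CC(=O)c1c(O)cccc1OCc1ccccc1 | intermediate (not isolated)
5 | 5-(benzyloxy)-2-methyl-4H-chromen-4-one | Cc1cc(=O)c2c(OCc3ccccc3)cccc2o1 | intermediate
6 | (2R)-5-(benzyloxy)-2-methyl-2,3-dihydro-4H-chromen-4-one | O=C1C[C@@H](C)Oc2cccc(OCc3ccccc3)c21 | intermediate
7 | (2R,4S)-5-(benzyloxy)-2-methyl-3,4-dihydro-2H-chromen-4-ol (cis) | O[C@H]1C[C@@H](C)Oc2cccc(OCc3ccccc3)c21 | intermediate
8 | allyltrimethylsilane | C=CC[Si](C)(C)C | starting material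
9 | (2R)-5-(benzyloxy)-2-methyl-3,4-dihydro-2H-chromen-4-ylium | [CH+]1C[C@@H](C)Oc2cccc(OCc3ccccc3)c21 | intermediate (not isolated)
10 | (2R,4R)-5-(benzyloxy)-2-methyl-4-(prop-2-en-1-yl)-3,4-dihydro-2H-chromene (2,4-trans) | C=CC[C@@H]1C[C@@H](C)Oc2cccc(OCc3ccccc3)c21 | intermediate
11 | 3-[(2R,4R)-5-(benzyloxy)-2-methyl-3,4-dihydro-2H-chromen-4-yl]propane-1,2-diol (both carbinol epimers) | OCC(O)C[C@@H]1C[C@@H](C)Oc2cccc(OCc3ccccc3)c21 | intermediate (not isolated)
12 | 2-[(2R,4S)-5-(benzyloxy)-2-methyl-3,4-dihydro-2H-chromen-4-yl]acetaldehyde | O=CC[C@@H]1C[C@@H](C)Oc2cccc(OCc3ccccc3)c21 | intermediate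
13 | malonic acid | OC(=O)CC(O)=O | starting material
14 | 2-{2-[(2R,4R)-5-(benzyloxy)-2-methyl-3,4-dihydro-2H-chromen-4-yl]ethylidene}propanedioic acid | OC(=O)C(=CC[C@@H]1C[C@@H](C)Oc2cccc(OCc3ccccc3)c21)C(O)=O | intermediate (not isolated)
15 | 2-{(E)-2-[(2R,4S)-5-(benzyloxy)-2-methyl-3,4-dihydro-2H-chromen-4-yl]ethenyl}propanedioic acid | OC(=O)C(/C=C/[C@@H]1C[C@@H](C)Oc2cccc(OCc3ccccc3)c21)C(O)=O | intermediate (not isolated)
16 | (3E)-4-[(2R,4S)-5-(benzyloxy)-2-methyl-3,4-dihydro-2H-chromen-4-yl]but-3-enoic acid | OC(=O)C/C=C/[C@@H]1C[C@@H](C)Oc2cccc(OCc3ccccc3)c21 | intermediate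
17 | methyl (3E)-4-[(2R,4S)-5-(benzyloxy)-2-methyl-3,4-dihydro-2H-chromen-4-yl]but-3-enoate | COC(=O)C/C=C/[C@@H]1C[C@@H](C)Oc2cccc(OCc3ccccc3)c21 | intermediate
18 | lithium (3E)-4-[(2R,4S)-5-(benzyloxy)-2-methyl-3,4-dihydro-2H-chromen-4-yl]-1-methoxybuta-1,3-dien-1-olate | [Li]OC(OC)=C/C=C/[C@@H]1C[C@@H](C)Oc2cccc(OCc3ccccc3)c21 | intermediate (not isolated)
19 | tert-butyl({(3E)-4-[(2R,4S)-5-(benzyloxy)-2-methyl-3,4-dihydro-2H-chromen-4-yl]-1-methoxybuta-1,3-dien-1-yl}oxy)dimethylsilane | COC(O[Si](C)(C)C(C)(C)C)=C/C=C/[C@@H]1C[C@@H](C)Oc2cccc(OCc3ccccc3)c21 | intermediate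
20 | 3-methoxyphenol | COc1cccc(O)c1 | starting material
21 | 1-methoxy-3-(methoxymethoxy)benzene | COCOc1cccc(OC)c1 | intermediate
22 | [2-methoxy-6-(methoxymethoxy)phenyl]lithium | [Li]c1c(OC)cccc1OCOC | intermediate (not isolated)
23 | 2-iodo-1-methoxy-3-(methoxymethoxy)benzene | COCOc1cccc(OC)c1I | intermediate
24 | 2-iodo-3-methoxyphenol | COc1cccc(O)c1I | intermediate
25 | 2-iodo-3-methoxyphenyl trifluoromethanesulfonate | COc1cccc(OS(=O)(=O)C(F)(F)F)c1I | intermediate
26 | 2-lithio-3-methoxyphenyl trifluoromethanesulfonate | COc1cccc(OS(=O)(=O)C(F)(F)F)c1[Li] | intermediate (not isolated)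
27 | 3-methoxybenzyne (1-methoxycyclohexa-1,3-dien-5-yne) | COC1=CC=CC#C1 | intermediate (not isolated)
28 | tert-butyl({4-[(2R,4S)-5-(benzyloxy)-2-methyl-3,4-dihydro-2H-chromen-4-yl]-1,8-dimethoxy-1,4-dihydronaphthalen-1-yl}oxy)dimethylsilane (diastereomer mixture at the dihydronaphthalene carbons) | COc1cccc2c1C(OC)(O[Si](C)(C)C(C)(C)C)C=CC2[C@@H]1C[C@@H](C)Oc2cccc(OCc3ccccc3)c21 | intermediate (not isolated)
29 | 4-[(2R,4S)-5-(benzyloxy)-2-methyl-3,4-dihydro-2H-chromen-4-yl]-8-methoxynaphthalen-1(4H)-one | O=C1C=CC([C@@H]2C[C@@H](C)Oc3cccc(OCc4ccccc4)c32)c2cccc(OC)c12 | intermediate (not isolated)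
30 | 4-[(2R,4S)-5-(benzyloxy)-2-methyl-3,4-dihydro-2H-chromen-4-yl]-8-methoxynaphthalen-1-ol | Oc1ccc([C@@H]2C[C@@H](C)Oc3cccc(OCc4ccccc4)c32)c2cccc(OC)c12 | intermediate
31 | (2R,4S)-5-(benzyloxy)-4-(4,5-dimethoxynaphthalen-1-yl)-2-methyl-3,4-dihydro-2H-chromene | COc1ccc([C@@H]2C[C@@H](C)Oc3cccc(OCc4ccccc4)c32)c2cccc(OC)c12 | intermediate
32 | (2R,4S)-4-(4,5-dimethoxynaphthalen-1-yl)-2-methyl-3,4-dihydro-2H-chromen-5-ol (cladonaphchrom A) | COc1cccc2c([C@@H]3C[C@@H](C)Oc4cccc(O)c43)ccc(OC)c12 | target

**Step count**

Total: 16 steps. Longest linear sequence: 12 steps (steps 1–9 and 14–16); the aryne precursor takes 4 steps (10–13) in a separate branch.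

**Steps most likely to fail**

Step 14. The aryne may add across the ketene acetal double bond in a [2+2] sense or react by an ene pathway instead of the [4+2] mode, may add with the reverse orientation, or the silyl acetal may be cleaved by n-BuLi before the exchange is complete. The fallback sets out from chromanol 7 and rejoins the route at 31. Alcohol 7 is ionised with Bi(OTf)3 in CH2Cl2 at low temperature in the presence of commercial 1,8-dimethoxynaphthalene. Friedel–Crafts alkylation by cation 9 at the position para to a methoxy group, pseudo-axial and therefore trans to the C2 methyl group, should give 31 directly. No compound outside the list is made on the way (F0).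

Step 3. Facial discrimination at the C2=C3 bond of the 5-alkoxychromone may be insufficient, so that C2 is set with low enantiomeric purity. The fallback sets out from chromone 5 and rejoins at 7, replacing asymmetric catalysis by resolution. Copper hydride reduction with an achiral ligand (Cu(OAc)2, 1,2-bis(diphenylphosphino)benzene, (EtO)2MeSiH, t-BuOH) should give racemic 5-(benzyloxy)-2-methyl-2,3-dihydro-4H-chromen-4-one F1. NaBH4 in MeOH should then give the racemic cis-5-(benzyloxy)-2-methyl-3,4-dihydro-2H-chromen-4-ol F2, which is freed from the minor trans isomer. Candida antarctica lipase B with vinyl acetate is expected, by its usual preference for the (R)-carbinol of aryl alkyl carbinols, to acylate the (4R)-enantiomer to (2S,4R)-5-(benzyloxy)-2-methyl-3,4-dihydro-2H-chromen-4-yl acetate F3. The unreacted alcohol is then 7.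

Step 7. The double bond may fail to move fully out of conjugation during decarboxylation, giving mixtures of 2- and 3-enoic acids or of alkene isomers. The fallback sets out from aldehyde 12 and rejoins at 19. Still–Gennari olefination (methyl bis(2,2,2-trifluoroethyl)phosphonoacetate, KN(SiMe3)2, 18-crown-6, THF, −78 °C) should give methyl (2Z)-4-[(2R,4R)-5-(benzyloxy)-2-methyl-3,4-dihydro-2H-chromen-4-yl]but-2-enoate F4. γ-Deprotonation of this (Z)-enoate with LiN(i-Pr)2 in THF/DMPU and O-silylation with TBSCl is expected, from the known stereospecificity of kinetic enoate deconjugation (Z-2-enoates give E-dienolates), to give the (3E)-diene 19.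

**Further compounds**

F0 | step 14 | none | none
F1 | step 3 | racemic 5-(benzyloxy)-2-methyl-2,3-dihydro-4H-chromen-4-one | CC1CC(=O)c2c(OCc3ccccc3)cccc2O1
F2 | step 3 | racemic cis-5-(benzyloxy)-2-methyl-3,4-dihydro-2H-chromen-4-ol ((2RS,4SR)) | CC1CC(O)c2c(OCc3ccccc3)cccc2O1
F3 | step 3 | (2S,4R)-5-(benzyloxy)-2-methyl-3,4-dihydro-2H-chromen-4-yl acetate | CC(=O)O[C@@H]1C[C@H](C)Oc2cccc(OCc3ccccc3)c21
F4 | step 7 | methyl (2Z)-4-[(2R,4R)-5-(benzyloxy)-2-methyl-3,4-dihydro-2H-chromen-4-yl]but-2-enoate | COC(=O)/C=C\C[C@@H]1C[C@@H](C)Oc2cccc(OCc3ccccc3)c21
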